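**Retrosynthetic overview** (side chain numbered C1 at the ring to C17)

1. The quinone is unmasked last by para-oxidation of a 2-alkyl-6-methoxy-3-methylphenol; its six-membered carbocycle is the only ring, is bought as 2-methoxy-5-methylphenol, and no ring is formed in the route.
2. C2=C3 (cross-metathesis, then hydrogenation) joins an ortho-allylphenol, made by aromatic Claisen rearrangement, to a terminal alkene holding C3–C17; C7–C8 is a copper-catalysed alkyl–alkyl coupling.
3. Enabling feature: C8–C17 is CH2(C8)–[CH(CH3)–CH2]3–CH(CH3)–CH2CH3 with the methines C9, C11, C13 and C15 all syn, a head-to-tail repeat in which every CH(CH3)–CH2 unit is a vinyl group plus a methyl group, so one operation can be repeated along the chain.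
4. Key disconnection: C11–C12, made by palladium-catalysed vinylation (bromoethene) of the primary alane that zirconium-catalysed asymmetric methylalumination of (4S)-4-methylhex-1-ene gives in the same flask; this three-component operation sets C13 and forms C13–CH3 and C12–C11, and two more rounds with the same zirconocene antipode set C11 and C9.
5. C15 is bought together with the ethyl end as (2S)-1-bromo-2-methylbutane.

Key step: step 2

Assumption: the (+)-antipode of bis(1-neomenthylindenyl)zirconium dichloride is taken to deliver the (2S)-configured 2-methylalkylalanes drawn; should the opposite hold, the (−)-antipode is used in steps 2 to 4 and nothing else changes.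

Step 1
Reactants: 1 (2S)-1-bromo-2-methylbutane; 2 bromoethene
Product: 4 (4S)-4-methylhex-1-ene, via methylbutyl Grignard reagent 3 (not isolated)
Conditions: 1, Mg, Et2O, reflux; then 2, NiCl2(dppp) (1 mol%), Et2O, 0 °C to rt; fractional distillation
Reagents that add atoms: none
Why: Nickel-catalysed Kumada–Corriu coupling of a primary alkyl Grignard reagent with a vinyl halide is routine, the chelating diphosphine suppressing β-hydride elimination, and the C15 stereocentre, β to magnesium, takes no part.

Step 2
Reactants: 4 (4S)-4-methylhex-1-ene; 2 bromoethene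
Product: 6 (4R,6S)-4,6-dimethyloct-1-ene, via dimethylhexyl alane 5 (not isolated)
Conditions: Al(CH3)3 (2 equiv), (+)-bis(1-neomenthylindenyl)zirconium dichloride ZrCl2(C19H25)2 (4 mol%), methylaluminoxane [Al(CH3)O]n (1 equiv), CH2Cl2, 0 °C to rt; volatiles removed in vacuo; then Zn(OTf)2 (1 equiv), DMF, 70 °C; then 2 (6 equiv), PdCl2(DPEphos) (3 mol%), iBu2AlH (6 mol%), DMF, rt
Reagents that add atoms: trimethylaluminium, C[Al](C)C
Why: Al(CH3)3 and methylaluminoxane turn the zirconium dichloride into a cationic methylzirconocene that inserts the terminal alkene of 4 by four-centre syn-carbometalation, the methyl group going to the internal carbon C13 and zirconium to the terminal carbon C12, after which alkyl–methyl exchange with Al(CH3)3 releases alane 5 and restores the Zr–CH3 bond. In the same flask Zn(OTf)2 in DMF relays the primary alkyl group of 5 to the vinylpalladium bromide that zerovalent palladium (from PdCl2(DPEphos) and iBu2AlH) forms with bromoethene 2 by oxidative addition, and reductive elimination makes the C12–C11 bond (Negishi coupling), so that three components, 4, Al(CH3)3 and 2, end up in 6. The closest known reaction type is the zirconium-catalysed asymmetric carboalumination of 1-alkenes run in tandem with palladium-catalysed vinylation, used to grow reduced polypropionate chains by one CH(CH3)–CH2 unit per operation; no ring is closed. The one new stereocentre, C13, is set by the catalyst, whose chiral neomenthylindenyl ligands admit one enantioface of the monosubstituted alkene to the Zr–CH3 bond, while the resident C15 centre, one CH2 group away, is expected to act only as a minor modifier, the syn pairing being the matched one. The step needs the metal at the CH2 terminus, which the monosubstituted alkene secures, carbometalation in preference to β-hydride transfer, which the chlorinated solvent and methylaluminoxane favour, and face selectivity, which is expected to be useful but not complete, so that the C13 epimer is carried as a diastereomer and removed at alcohol 11. In the coupling the primary alkyl group must leave aluminium in preference to the two methyl groups, any methyl transfer giving only propene that escapes as a gas, and the vinyl group so installed is the alkene that the next round needs, its CH carbon becoming the methine C11.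

Step 3
Reactants: 6 (4R,6S)-4,6-dimethyloct-1-ene; 2 bromoethene
Product: 8 (4R,6S,8S)-4,6,8-trimethyldec-1-ene, via trimethyloctyl alane 7 (not isolated)
Conditions: Al(CH3)3 (2 equiv), (+)-ZrCl2(C19H25)2 (4 mol%), [Al(CH3)O]n (1 equiv), CH2Cl2, 0 °C to rt; volatiles removed in vacuo; then Zn(OTf)2 (1 equiv), DMF, 70 °C; then 2 (6 equiv), PdCl2(DPEphos) (3 mol%), iBu2AlH (6 mol%), DMF, rt
Reagents that add atoms: trimethylaluminium, C[Al](C)C
Why: The same tandem of zirconium-catalysed asymmetric carboalumination and palladium-catalysed vinylation (Negishi coupling) is repeated on the new terminal alkene, the catalyst placing the methyl group on C11 from the same enantioface as before so that C11 is syn to C13, and the vinylation forming C10–C9.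

Step 4
Reactants: 8 (4R,6S,8S)-4,6,8-trimethyldec-1-ene
Product: 11 (2S,4S,6S,8S)-2,4,6,8-tetramethyldecan-1-ol, via tetramethyldecyl alane 9 (not isolated), via aluminium alkoxide 10 (not isolated)
Conditions: Al(CH3)3 (2 equiv), (+)-ZrCl2(C19H25)2 (4 mol%), [Al(CH3)O]n (1 equiv), CH2Cl2, 0 °C to rt; then dry O2, 0 °C to rt; aq. HCl; SiO2 chromatography
Reagents that add atoms: trimethylaluminium, C[Al](C)C; dioxygen, O=O
Why: A third zirconium-catalysed asymmetric carboalumination sets C9 under the same catalyst control, and oxidation of the C–Al bonds with O2 followed by hydrolysis gives the primary alcohol, the polar stage at which the minor diastereomers gathered over three rounds should be removable by chromatography.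

Step 5
Reactants: 11 (2S,4S,6S,8S)-2,4,6,8-tetramethyldecan-1-ol
Product: 12 (2S,4S,6S,8S)-2,4,6,8-tetramethyldecyl 4-methylbenzenesulfonate
Conditions: TsCl, pyridine, DMAP (cat.), CH2Cl2, 0 °C to rt
Reagents that add atoms: 4-methylbenzenesulfonyl chloride (TsCl), Cc1ccc(cc1)S(=O)(=O)Cl
Why: Sulfonylation of a primary alcohol (tosylation) is routine, makes C8 an electrophile and does not touch the β-stereocentre at C9.

Step 6
Reactants: 12 (2S,4S,6S,8S)-2,4,6,8-tetramethyldecyl 4-methylbenzenesulfonate; 13 6-bromohex-1-ene
Product: 15 (8R,10R,12S,14S)-8,10,12,14-tetramethylhexadec-1-ene, via hexenyl Grignard reagent 14 (not isolated)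
Conditions: 13, Mg, THF, rt; then 12, Li2CuCl4 (5 mol%), THF, −78 °C to rt
Reagents that add atoms: none
Why: Copper-catalysed alkyl–alkyl cross-coupling of a Grignard reagent with a primary tosylate should displace the sulfonate at the β-branched but primary C8 by an SN2-type path in which no stereocentre takes part, the terminal alkene of the Grignard reagent being inert.

Step 7
Reactants: 16 2-methoxy-5-methylphenol
Product: 17 1-methoxy-4-methyl-2-(prop-2-en-1-yloxy)benzene
Conditions: allyl bromide, K2CO3, acetone, reflux
Reagents that add atoms: allyl bromide, C=CCBr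
Why: Williamson ether synthesis of a phenoxide with a reactive allylic bromide, for which O-alkylation is expected under these conditions.

Step 8
Reactants: 17 1-methoxy-4-methyl-2-(prop-2-en-1-yloxy)benzene
Product: 18 6-methoxy-3-methyl-2-(prop-2-en-1-yl)phenol
Conditions: N,N-diethylaniline, 200 °C (sealed tube)
Reagents that add atoms: none
Why: Aromatic Claisen rearrangement ([3,3]-sigmatropic shift, then tautomerisation) should deliver the allyl group to the only unsubstituted ortho carbon, the one between the oxygen and the ring methyl, since the other ortho carbon carries the methoxy group.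

Step 9
Reactants: 15 (8R,10R,12S,14S)-8,10,12,14-tetramethylhexadec-1-ene; 18 6-methoxy-3-methyl-2-(prop-2-en-1-yl)phenol (3 equiv)
Product: 19 6-methoxy-3-methyl-2-[(2E,9R,11R,13S,15S)-9,11,13,15-tetramethylheptadec-2-en-1-yl]phenol (E drawn; the E/Z mixture is carried on)
Conditions: second-generation Grubbs catalyst RuCl2(=CHPh)(PCy3)(H2IMes) (5 mol%), 1,4-benzoquinone (10 mol%), CH2Cl2, 40 °C
Reagents that add atoms: none
Why: Olefin cross-metathesis of two terminal alkenes is driven by loss of ethene, and with the cheap phenol 18 in excess and benzoquinone suppressing double-bond migration the chain alkene 15 should end mostly in the cross product, whose alkene geometry is irrelevant because it is hydrogenated next.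

Step 10
Reactants: 19 6-methoxy-3-methyl-2-[(2E,9R,11R,13S,15S)-9,11,13,15-tetramethylheptadec-2-en-1-yl]phenol
Product: 20 6-methoxy-3-methyl-2-[(9R,11R,13S,15S)-9,11,13,15-tetramethylheptadecyl]phenol
Conditions: H2 (1 atm), Pd/C, EtOAc, rt
Reagents that add atoms: none
Why: Heterogeneous catalytic hydrogenation of a 1,2-disubstituted alkene should leave the arene and the remote stereocentres unaffected.

Step 11
Reactants: 20 6-methoxy-3-methyl-2-[(9R,11R,13S,15S)-9,11,13,15-tetramethylheptadecyl]phenol
Product: 21 5-methoxy-2-methyl-3-[(9R,11R,13S,15S)-9,11,13,15-tetramethylheptadecyl]cyclohexa-2,5-diene-1,4-dione (CNP0330767.1)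
Conditions: Co(salen), Co(C16H14N2O2) (20 mol%), O2 (1 atm), DMF, rt
Reagents that add atoms: dioxygen, O=O
Why: Cobalt–salen-catalysed aerobic phenol oxidation should convert a phenol with both ortho positions blocked (OCH3 and the chain) and a free para position into the para-quinone through the phenoxyl radical and its oxygenation at the para carbon, as for other 2,6-disubstituted phenols, with no stereocentre nearby.

**Compound list**

1 | (2S)-1-bromo-2-methylbutane | CC[C@H](C)CBr | starting material
2 | bromoethene (vinyl bromide) | C=CBr | starting material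
3 | [(2S)-2-methylbutyl]magnesium bromide (formed in the flask, not isolated) | CC[C@H](C)C[Mg]Br | intermediate
4 | (4S)-4-methylhex-1-ene | CC[C@H](C)CC=C | intermediate
5 | [(2S,4S)-2,4-dimethylhexyl]dimethylalane (formed in the flask, not isolated) | CC[C@H](C)C[C@H](C)C[Al](C)C | intermediate
6 | (4R,6S)-4,6-dimethyloct-1-ene | CC[C@H](C)C[C@H](C)CC=C | intermediate
7 | dimethyl[(2S,4S,6S)-2,4,6-trimethyloctyl]alane (formed in the flask, not isolated) | CC[C@H](C)C[C@H](C)C[C@H](C)C[Al](C)C | intermediate
8 | (4R,6S,8S)-4,6,8-trimethyldec-1-ene | CC[C@H](C)C[C@H](C)C[C@H](C)CC=C | intermediate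
9 | dimethyl[(2S,4S,6S,8S)-2,4,6,8-tetramethyldecyl]alane (formed in the flask, not isolated) | CC[C@H](C)C[C@H](C)C[C@H](C)C[C@H](C)C[Al](C)C | intermediate
10 | dimethoxy[(2S,4S,6S,8S)-2,4,6,8-tetramethyldecan-1-olato]aluminium (formed in the flask, not isolated) | CC[C@H](C)C[C@H](C)C[C@H](C)C[C@H](C)CO[Al](OC)OC | intermediate
11 | (2S,4S,6S,8S)-2,4,6,8-tetramethyldecan-1-ol | CC[C@H](C)C[C@H](C)C[C@H](C)C[C@H](C)CO | intermediate
12 | (2S,4S,6S,8S)-2,4,6,8-tetramethyldecyl 4-methylbenzenesulfonate | CC[C@H](C)C[C@H](C)C[C@H](C)C[C@H](C)COS(=O)(=O)c1ccc(C)cc1 | intermediate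
13 | 6-bromohex-1-ene | C=CCCCCBr | starting material
14 | hex-5-enylmagnesium bromide (formed in the flask, not isolated) | C=CCCCC[Mg]Br | intermediate
15 | (8R,10R,12S,14S)-8,10,12,14-tetramethylhexadec-1-ene | CC[C@H](C)C[C@H](C)C[C@H](C)C[C@H](C)CCCCCC=C | intermediate
16 | 2-methoxy-5-methylphenol | COc1ccc(C)cc1O | starting material
17 | 1-methoxy-4-methyl-2-(prop-2-en-1-yloxy)benzene | COc1ccc(C)cc1OCC=C | intermediate
18 | 6-methoxy-3-methyl-2-(prop-2-en-1-yl)phenol | COc1ccc(C)c(CC=C)c1O | intermediate
19 | 6-methoxy-3-methyl-2-[(2E,9R,11R,13S,15S)-9,11,13,15-tetramethylheptadec-2-en-1-yl]phenol | CC[C@H](C)C[C@H](C)C[C@H](C)C[C@H](C)CCCCC/C=C/Cc1c(C)ccc(OC)c1O | intermediate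
20 | 6-methoxy-3-methyl-2-[(9R,11R,13S,15S)-9,11,13,15-tetramethylheptadecyl]phenol | CC[C@H](C)C[C@H](C)C[C@H](C)C[C@H](C)CCCCCCCCc1c(C)ccc(OC)c1O | intermediate
21 | 5-methoxy-2-methyl-3-[(9R,11R,13S,15S)-9,11,13,15-tetramethylheptadecyl]cyclohexa-2,5-diene-1,4-dione | CC[C@H](C)C[C@H](C)C[C@H](C)C[C@H](C)CCCCCCCCC1=C(C)C(=O)C=C(OC)C1=O | target

**Step count**

Total: 11 steps. Longest linear sequence: 9 steps (1, 2, 3, 4, 5, 6, 9, 10, 11); steps 7 and 8 form the short second branch.

**Steps most likely to fail**

Step 2. The zirconocene may discriminate the two faces of the monosubstituted alkene incompletely, so that a C13 epimer is carried through the later rounds. Transfer of the primary alkyl group from aluminium to palladium may stall or be outrun by methyl transfer. The volatile seven-carbon alkene may also be lost before carbometalation is complete.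
Fallback: C13 is taken from the chiral pool by a stereospecific substitution, and the C12–C11 bond is then made by a separate nickel-catalysed vinylation; it sets out from bromide 1 and returns at alkene 6. tert-Butyl (S)-lactate is triflated (Tf2O, 2,6-lutidine, CH2Cl2, −78 °C) to tert-butyl (2S)-2-{[(trifluoromethyl)sulfonyl]oxy}propanoate F1. Grignard reagent 3, made from 1 as in step 1, displaces the triflate under ZnCl2 catalysis (THF, 0 °C) with inversion at the lactate carbon, which forms the C14–C13 bond and gives tert-butyl (2S,4S)-2,4-dimethylhexanoate F2. LiAlH4 (Et2O, 0 °C) reduces F2 to (2S,4S)-2,4-dimethylhexan-1-ol F3, at which stage a minor diastereomer can be removed. CBr4 and PPh3 (CH2Cl2, 0 °C) convert F3 into (2S,4S)-1-bromo-2,4-dimethylhexane F4, and Mg in Et2O gives [(2S,4S)-2,4-dimethylhexyl]magnesium bromide F5, which is vinylated with bromoethene 2 (NiCl2(dppp), Et2O) to 6.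

Step 9. Self-metathesis of both partners competes statistically, and ruthenium-hydride-induced double-bond migration in the allylarene before metathesis would give chain-shortened homologues that are hard to separate.
Fallback: the aryl–C1 bond is made instead of C2=C3, by B-alkyl Suzuki coupling; it sets out from tosylate 12 and phenol 16 and returns at phenol 20. Tosylate 12 is coupled (Li2CuCl4, THF) with hept-6-enylmagnesium bromide F6 (from 7-bromohept-1-ene and Mg) to (9R,11R,13S,15S)-9,11,13,15-tetramethylheptadec-1-ene F7. Phenol 16 is protected (MOMCl, iPr2NEt, CH2Cl2) as 1-methoxy-2-(methoxymethoxy)-4-methylbenzene F8, lithiated ortho to the acetal oxygen (n-BuLi, TMEDA, THF, 0 °C) to [3-methoxy-2-(methoxymethoxy)-6-methylphenyl]lithium F9 and iodinated (I2) to 2-iodo-4-methoxy-3-(methoxymethoxy)-1-methylbenzene F10. Hydroboration of F7 with 9-BBN gives 9-[(9R,11R,13S,15S)-9,11,13,15-tetramethylheptadecyl]-9-borabicyclo[3.3.1]nonane F11, which is coupled with F10 (Pd(dppf)Cl2, K3PO4, THF/DMF/H2O, 60 °C) to 1-methoxy-2-(methoxymethoxy)-4-methyl-3-[(9R,11R,13S,15S)-9,11,13,15-tetramethylheptadecyl]benzene F12. HCl in methanol removes the acetal and gives 20.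

Step 11. The phenol oxidation may stall or be diverted: oxygenation at the para carbon flanked by the ring methyl may be slow, phenoxyl radicals may couple, and the lipophilic substrate may dissolve poorly in DMF.
Fallback: the para oxygen is brought in through a carbon substituent; it sets out from phenol 20 and returns at quinone 21. Duff formylation (hexamethylenetetramine, CF3CO2H, reflux; then aqueous acid) at the free para position gives 4-hydroxy-5-methoxy-2-methyl-3-[(9R,11R,13S,15S)-9,11,13,15-tetramethylheptadecyl]benzaldehyde F13. Dakin oxidation (H2O2, NaOH, THF/H2O) gives 5-methoxy-2-methyl-3-[(9R,11R,13S,15S)-9,11,13,15-tetramethylheptadecyl]benzene-1,4-diol F14, and Ag2O in diethyl ether oxidises the hydroquinone to 21.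

**Further compounds**

F1 | step 2 | tert-butyl (2S)-2-{[(trifluoromethyl)sulfonyl]oxy}propanoate | C[C@H](OS(=O)(=O)C(F)(F)F)C(=O)OC(C)(C)C
F2 | step 2 | tert-butyl (2S,4S)-2,4-dimethylhexanoate | CC[C@H](C)C[C@H](C)C(=O)OC(C)(C)C
F3 | step 2 | (2S,4S)-2,4-dimethylhexan-1-ol | CC[C@H](C)C[C@H](C)CO
F4 | step 2 | (2S,4S)-1-bromo-2,4-dimethylhexane | CC[C@H](C)C[C@H](C)CBr
F5 | step 2 | [(2S,4S)-2,4-dimethylhexyl]magnesium bromide | CC[C@H](C)C[C@H](C)C[Mg]Br
F6 | step 9 | hept-6-enylmagnesium bromide | C=CCCCCC[Mg]Br
F7 | step 9 | (9R,11R,13S,15S)-9,11,13,15-tetramethylheptadec-1-ene | CC[C@H](C)C[C@H](C)C[C@H](C)C[C@H](C)CCCCCCC=C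
F8 | step 9 | 1-methoxy-2-(methoxymethoxy)-4-methylbenzene | COCOc1cc(C)ccc1OC
F9 | step 9 | [3-methoxy-2-(methoxymethoxy)-6-methylphenyl]lithium | [Li]c1c(C)ccc(OC)c1OCOC
F10 | step 9 | 2-iodo-4-methoxy-3-(methoxymethoxy)-1-methylbenzene | Cc1ccc(OC)c(OCOC)c1I
F11 | step 9 | 9-[(9R,11R,13S,15S)-9,11,13,15-tetramethylheptadecyl]-9-borabicyclo[3.3.1]nonane | CC[C@H](C)C[C@H](C)C[C@H](C)C[C@H](C)CCCCCCCCB1C2CCCC1CCC2
F12 | step 9 | 1-methoxy-2-(methoxymethoxy)-4-methyl-3-[(9R,11R,13S,15S)-9,11,13,15-tetramethylheptadecyl]benzene | CC[C@H](C)C[C@H](C)C[C@H](C)C[C@H](C)CCCCCCCCc1c(C)ccc(OC)c1OCOC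
F13 | step 11 | 4-hydroxy-5-methoxy-2-methyl-3-[(9R,11R,13S,15S)-9,11,13,15-tetramethylheptadecyl]benzaldehyde | CC[C@H](C)C[C@H](C)C[C@H](C)C[C@H](C)CCCCCCCCc1c(C)c(C=O)cc(OC)c1O
F14 | step 11 | 5-methoxy-2-methyl-3-[(9R,11R,13S,15S)-9,11,13,15-tetramethylheptadecyl]benzene-1,4-diol | CC[C@H](C)C[C@H](C)C[C@H](C)C[C@H](C)CCCCCCCCc1c(C)c(O)cc(OC)c1O
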